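**Plan**

- Retrosynthesis: the two phenolic O–H bonds go back to benzyl ethers, the C2–H bond to a chromone C2=C3 double bond, and ring B is then cut at C4a–C4, C4–C3 and O1–C2.
- Enabling feature: the C4 carbonyl lies between C4a of ring A (the benzene ring) and C3 of ring B (the pyranone ring). It can therefore be CO placed between an aryl iodide carbon and a terminal alkyne whose two sp carbons become C3 and C2, the latter already carrying the C15 chain.
- Forward: ring A is bought as 2,5-dihydroxybenzaldehyde and converted in five steps into 3,6-bis(benzyloxy)-2-iodophenol. The chain enters as 1-heptadecyne, made in one step from 1-bromopentadecane. Ring B is closed by the three-component carbonylative annulation.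
- Protecting groups: benzyl ethers are used on the C5 and C8 oxygens so that the final deprotection is a neutral hydrogenolysis that cannot open the chromanone.
- Stereochemistry: the only stereocentre, C2 (R), is set after ring closure by ligand-controlled copper hydride conjugate reduction of the chromone and is not touched afterwards.

Key step: step 7

Remark on the chemistry: (S)-DTBM-SEGPHOS is assumed to direct hydride to the Si face of C2; if the sense of induction is the opposite, the (R)-ligand is used with no other change.

**Route**

Step 1
Reactants: 1 2,5-dihydroxybenzaldehyde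
Product: 2 2,5-bis(benzyloxy)benzaldehyde
Conditions: BnBr (2.5 equiv), K2CO3, DMF, 60 °C
Reagents that add atoms: benzyl bromide, BrCc1ccccc1
Why: Williamson ether synthesis, in which K2CO3 in DMF deprotonates both phenols, including the hydrogen-bonded C2 hydroxyl, and the phenoxides displace bromide from benzyl bromide while the aldehyde is untouched.

Step 2
Reactants: 2 2,5-bis(benzyloxy)benzaldehyde
Product: 4 2,5-bis(benzyloxy)phenol, via aryl formate 3 (not isolated)
Conditions: mCPBA, CH2Cl2, 0 °C to rt; aq. NaHCO3 wash; then K2CO3 (0.1 equiv), MeOH, rt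
Reagents that add atoms: 3-chloroperoxybenzoic acid (mCPBA), OOC(=O)c1cccc(Cl)c1
Why: Dakin-type Baeyer–Villiger oxidation, in which the aryl group of this electron-rich benzaldehyde migrates to oxygen in the peracid adduct to give the aryl formate, which catalytic carbonate in methanol cleaves by transesterification without touching the benzyl ethers.

Step 3
Reactants: 4 2,5-bis(benzyloxy)phenol
Product: 5 1,4-bis(benzyloxy)-2-(methoxymethoxy)benzene
Conditions: MOMCl, i-Pr2NEt, CH2Cl2, 0 °C to rt
Reagents that add atoms: chloromethyl methyl ether, COCCl
Why: O-alkylation of the phenol with chloromethyl methyl ether and a hindered amine base installs the methoxymethyl acetal that will direct the metalation, under conditions to which benzyl ethers are inert.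

Step 4
Reactants: 5 1,4-bis(benzyloxy)-2-(methoxymethoxy)benzene
Product: 7 1,4-bis(benzyloxy)-2-iodo-3-(methoxymethoxy)benzene, via aryllithium 6 (not isolated)
Conditions: n-BuLi, TMEDA, THF, −78 to −20 °C; then I2, THF, −78 °C to rt
Reagents that add atoms: n-butyllithium, [Li]CCCC (its lithium is in aryllithium 6 only); iodine, II
Why: Directed ortho-metalation, in which the ring hydrogen flanked by the OMOM and OBn oxygens is the only one activated by two coordinating groups, so n-BuLi/TMEDA should remove it at low temperature faster than a benzylic hydrogen, and iodine traps the aryllithium.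

Step 5
Reactants: 7 1,4-bis(benzyloxy)-2-iodo-3-(methoxymethoxy)benzene
Product: 8 3,6-bis(benzyloxy)-2-iodophenol
Conditions: HCl (3 M aq.), MeOH/THF, 50 °C
Reagents that add atoms: none
Why: Acid-catalysed cleavage of the methoxymethyl acetal in methanol, with transfer of the CH2OMe unit to the solvent, frees the phenol next to iodine, while aryl benzyl ethers and the aryl iodide are stable to dilute HCl.

Step 6
Reactants: 9 1-bromopentadecane
Product: 10 1-heptadecyne
Conditions: LiC≡CH·H2NCH2CH2NH2 (1.5 equiv), DMSO, 10 °C to rt
Reagents that add atoms: lithium acetylide (as its ethylenediamine complex), [Li]C#C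
Why: SN2 alkylation of lithium acetylide by a primary bromide in DMSO, where the ethylenediamine complex dissolves and elimination is minor, extends the C15 chain by the two carbons that become C2 and C3.

Step 7
Reactants: 8 3,6-bis(benzyloxy)-2-iodophenol; 10 1-heptadecyne; 11 carbon monoxide
Product: 14 5,8-bis(benzyloxy)-2-pentadecyl-4H-chromen-4-one, via ynone 12 (not isolated), via enaminone 13 (not isolated)
Conditions: PdCl2(PPh3)2 (5 mol %), CO (20 bar), Et2NH (solvent), 120 °C, autoclave
Reagents that add atoms: diethylamine, CCNCC (its atoms are in enaminone 13 only and are lost again on ring closure; none remain in 14)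
Why: PdCl2(PPh3)2 is reduced in the amine to zerovalent palladium, which inserts into the C–I bond of 8; CO insertion gives the aroylpalladium iodide, amine-assisted transfer of the alkynyl group of 10 to palladium follows, and reductive elimination forms C4a–C4 and C4–C3 in ynone 12. Et2NH then adds to the ynone in conjugate fashion to give enaminone 13, and the neighbouring phenol attacks the amine-bearing β-carbon and expels Et2NH, which forms O1–C2. The closest known reaction type is the palladium-catalysed carbonylative Sonogashira coupling–cyclisation of 2-iodophenols with terminal alkynes to 2-substituted chromones. Ring B closes in the 6-endo mode (6-endo-dig counted on the ynone, an addition–elimination at the β-carbon of the enaminone), and no stereocentre is formed. The step needs carbonylative rather than direct alkynylation, which CO pressure and the absence of a copper salt should secure, because direct coupling would lead on to a 2-alkylbenzofuran; it also needs 6-endo rather than 5-exo closure (aurone), which the enaminone pathway opened by the secondary amine should secure. In the substrate only the hydroxyl next to iodine is free, so a single ring closure is possible, and the electron-rich aryl group migrates readily onto coordinated CO.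

Step 8
Reactants: 14 5,8-bis(benzyloxy)-2-pentadecyl-4H-chromen-4-one
Product: 15 (2R)-5,8-bis(benzyloxy)-2-pentadecyl-2,3-dihydro-4H-chromen-4-one
Conditions: Cu(OAc)2 (5 mol %), (S)-DTBM-SEGPHOS (5.5 mol %), (EtO)2MeSiH (2 equiv), t-BuOH (1.5 equiv), toluene, 0 °C to rt; aq. NH4Cl
Reagents that add atoms: none
Why: Copper hydride asymmetric conjugate reduction (1,4-hydrosilylation), a reaction type known for 2-substituted chromones, in which the bisphosphine-ligated monovalent copper hydride formed from Cu(OAc)2 and the silane adds hydride to C2, the chiral ligand directing it to the Si face (O1 > C3 > C1′) so that C2 becomes R, and t-BuOH protonates the copper enolate at C3 and returns the catalyst before the ketone can be reduced.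

Step 9
Reactants: 15 (2R)-5,8-bis(benzyloxy)-2-pentadecyl-2,3-dihydro-4H-chromen-4-one
Product: 16 (2R)-5,8-dihydroxy-2-pentadecyl-2,3-dihydro-4H-chromen-4-one
Conditions: H2 (1 atm), Pd/C (10 wt %), EtOAc/EtOH, rt; stopped after uptake of 2 equiv H2; filtration under argon
Reagents that add atoms: none
Why: Heterogeneous hydrogenolysis of the two aryl benzyl ethers runs under neutral conditions, so the β-aryloxy ketone cannot open by retro-oxa-Michael reaction and C2 stays R, while the C4 ketone, conjugated to the electron-rich ring and chelated by the new C5 hydroxyl, should be reduced much more slowly than the O–benzyl bonds are cleaved.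

**Compound list**

1 | 2,5-dihydroxybenzaldehyde | O=Cc1cc(O)ccc1O | starting material
2 | 2,5-bis(benzyloxy)benzaldehyde | O=Cc1cc(OCc2ccccc2)ccc1OCc1ccccc1 | intermediate
3 | 2,5-bis(benzyloxy)phenyl formate (not isolated) | O=COc1cc(OCc2ccccc2)ccc1OCc1ccccc1 | intermediate
4 | 2,5-bis(benzyloxy)phenol | Oc1cc(OCc2ccccc2)ccc1OCc1ccccc1 | intermediate
5 | 1,4-bis(benzyloxy)-2-(methoxymethoxy)benzene | COCOc1cc(OCc2ccccc2)ccc1OCc1ccccc1 | intermediate
6 | [3,6-bis(benzyloxy)-2-(methoxymethoxy)phenyl]lithium (not isolated) | [Li]c1c(OCOC)c(OCc2ccccc2)ccc1OCc1ccccc1 | intermediate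
7 | 1,4-bis(benzyloxy)-2-iodo-3-(methoxymethoxy)benzene | COCOc1c(I)c(OCc2ccccc2)ccc1OCc1ccccc1 | intermediate
8 | 3,6-bis(benzyloxy)-2-iodophenol | Oc1c(I)c(OCc2ccccc2)ccc1OCc1ccccc1 | intermediate
9 | 1-bromopentadecane | CCCCCCCCCCCCCCCBr | starting material
10 | 1-heptadecyne | C#CCCCCCCCCCCCCCCC | intermediate
11 | carbon monoxide | [C-]#[O+] | starting material
12 | 1-[3,6-bis(benzyloxy)-2-hydroxyphenyl]octadec-2-yn-1-one (not isolated) | CCCCCCCCCCCCCCCC#CC(=O)c1c(O)c(OCc2ccccc2)ccc1OCc1ccccc1 | intermediate
13 | 1-[3,6-bis(benzyloxy)-2-hydroxyphenyl]-3-(diethylamino)octadec-2-en-1-one (not isolated; alkene geometry left open) | CCCCCCCCCCCCCCCC(=CC(=O)c1c(O)c(OCc2ccccc2)ccc1OCc1ccccc1)N(CC)CC | intermediate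
14 | 5,8-bis(benzyloxy)-2-pentadecyl-4H-chromen-4-one | CCCCCCCCCCCCCCCc1cc(=O)c2c(OCc3ccccc3)ccc(OCc3ccccc3)c2o1 | intermediate
15 | (2R)-5,8-bis(benzyloxy)-2-pentadecyl-2,3-dihydro-4H-chromen-4-one | CCCCCCCCCCCCCCC[C@@H]1CC(=O)c2c(OCc3ccccc3)ccc(OCc3ccccc3)c2O1 | intermediate
16 | (2R)-5,8-dihydroxy-2-pentadecyl-2,3-dihydro-4H-chromen-4-one | CCCCCCCCCCCCCCC[C@@H]1CC(=O)c2c(O)ccc(O)c2O1 | target

**Totals**

Total step count: 9.
Longest linear sequence: 8 steps (steps 1 to 5, then 7, 8 and 9, from 2,5-dihydroxybenzaldehyde); the alkyne branch is step 6.

**Steps most likely to fail**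

Step 7 (key step). Oxidative addition at an iodide flanked by a hydroxyl and a benzyloxy group may be slow. Diethylamine could then capture the aroylpalladium intermediate as an amide, or alkynylation could occur without CO uptake and be followed by cyclisation to a benzofuran. The fallback makes the C4a–C4 bond by acylation of an aryllithium instead of by carbonylation. Alkyne 10 is deprotonated with n-BuLi (THF, −78 °C) to (heptadec-1-yn-1-yl)lithium F1, which is acylated with N-methoxy-N-methylcarbamoyl chloride to N-methoxy-N-methyloctadec-2-ynamide F2. Aryllithium 6, generated from 5 as in step 4, is added to F2 at −78 °C (Weinreb ketone synthesis) to give 1-[3,6-bis(benzyloxy)-2-(methoxymethoxy)phenyl]octadec-2-yn-1-one F3. Et2NH in EtOH should convert this ynone into 1-[3,6-bis(benzyloxy)-2-(methoxymethoxy)phenyl]-3-(diethylamino)octadec-2-en-1-one F4. HCl in MeOH then removes the methoxymethyl group and closes ring B with loss of diethylamine. This fallback sets out from 5 and 10 and returns to the route at chromone 14.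

Step 8. The copper hydride may discriminate the two faces of C2 poorly, since the flat chromone offers the ligand only a flexible chain to distinguish them, or it may go on to reduce the C4 carbonyl of the product. The fallback sets out from 14 and uses asymmetric hydrogenation with a ruthenium N-heterocyclic carbene catalyst made from Ru(cod)(2-methylallyl)2, a chiral imidazolinium salt and KOt-Bu (H2, toluene). This reduces both C2=C3 and C4=O and should give mainly the cis alcohol (2R,4S)-5,8-bis(benzyloxy)-2-pentadecyl-3,4-dihydro-2H-chromen-4-ol F5, the enantiomer of the carbene being chosen for the 2R series. Dess–Martin oxidation of the C4 hydroxyl, which erases that centre, returns to the route at 15.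

Step 4. n-BuLi may deprotonate a benzylic CH2 of one of the benzyl ethers in competition with the ring position, which leads on to Wittig rearrangement, or ring lithiation may stay incomplete at the low temperature needed to avoid this. The fallback sets out from 4 and replaces steps 3 to 5. The phenol is carbamoylated (ClC(O)NEt2, NaH, THF) to 2,5-bis(benzyloxy)phenyl N,N-diethylcarbamate F6. The carbamate is a much stronger directing group than the acetal, so s-BuLi/TMEDA in THF at −78 °C should lithiate the same position within minutes to give [3,6-bis(benzyloxy)-2-(diethylcarbamoyloxy)phenyl]lithium F7. This is quenched with iodine at −78 °C, before anionic Fries rearrangement can set in, to give 3,6-bis(benzyloxy)-2-iodophenyl N,N-diethylcarbamate F8. Saponification (NaOH, EtOH/H2O, reflux) returns to the route at iodophenol 8.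

Further compounds
F1 | step 7 | (heptadec-1-yn-1-yl)lithium | [Li]C#CCCCCCCCCCCCCCCC
F2 | step 7 | N-methoxy-N-methyloctadec-2-ynamide | CCCCCCCCCCCCCCCC#CC(=O)N(C)OC
F3 | step 7 | 1-[3,6-bis(benzyloxy)-2-(methoxymethoxy)phenyl]octadec-2-yn-1-one | CCCCCCCCCCCCCCCC#CC(=O)c1c(OCOC)c(OCc2ccccc2)ccc1OCc1ccccc1
F4 | step 7 | 1-[3,6-bis(benzyloxy)-2-(methoxymethoxy)phenyl]-3-(diethylamino)octadec-2-en-1-one | CCCCCCCCCCCCCCCC(=CC(=O)c1c(OCOC)c(OCc2ccccc2)ccc1OCc1ccccc1)N(CC)CC
F5 | step 8 | (2R,4S)-5,8-bis(benzyloxy)-2-pentadecyl-3,4-dihydro-2H-chromen-4-ol | CCCCCCCCCCCCCCC[C@@H]1C[C@H](O)c2c(OCc3ccccc3)ccc(OCc3ccccc3)c2O1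
F6 | step 4 | 2,5-bis(benzyloxy)phenyl N,N-diethylcarbamate | CCN(CC)C(=O)Oc1cc(OCc2ccccc2)ccc1OCc1ccccc1
F7 | step 4 | [3,6-bis(benzyloxy)-2-(diethylcarbamoyloxy)phenyl]lithium | [Li]c1c(OC(=O)N(CC)CC)c(OCc2ccccc2)ccc1OCc1ccccc1
F8 | step 4 | 3,6-bis(benzyloxy)-2-iodophenyl N,N-diethylcarbamate | CCN(CC)C(=O)Oc1c(I)c(OCc2ccccc2)ccc1OCc1ccccc1
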